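**Retrosynthetic overview**

1. Target 28 ⇐ hydroxyquinone 27 by O-methylation of the C3 hydroxyl (ring locants: C1/C4 carbonyl, C2/C3 oxygenated, C5 methyl, C6 chain).
2. 27 ⇐ siloxyalkyne 19 (C1, C6 and the whole C50 chain) + cyclobutenone 24 (C2–C5). Ring bonds C1–C2 and C5–C6 are made together by a [2+2] cycloaddition across the enone C2=C5 bond of 24; the shared C2–C5 bond then opens (two-carbon ring expansion).
3. Enabling feature: ring atoms C2(OMe)–C3(O)–C4(O)–C5(Me) carry the oxygen pattern of squaric acid. A temporary C2–C5 bond folds them into a strained cyclobutenone whose C4 ketal leaves C3=O as the only acceptor, so C5 is the enone β-carbon and C2 the α-carbon, matched to the nucleophilic chain carbon (C6) and electrophilic oxygenated carbon (C1) of the siloxyalkyne.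
4. 19 ⇐ C50 allylic bromide 15 (ethynyl Grignard, then acetylide oxidation and O-silylation); 15 ⇐ two geranylgeraniol-derived C20 blocks (allylic sulfone coupling) + (R)-citronellyl bromide (copper-catalysed Grignard coupling), which supplies the only stereocentre.
5. Ring order: purchased four-membered squarate ring (temporary), transient cyclobutene of a bicyclo[2.2.0]hexenone, then the six-membered quinone ring by its opening.

Key step: step 16

Remark: (2E,6E,10E)-geranylgeraniol, (R)-citronellyl bromide and dimethyl squarate are taken as purchased; the chain stereocentre keeps the spatial arrangement of (R)-citronellyl bromide and is named S in the C30 and C50 compounds only because chain extension reverses the CIP ranking of its two methylene arms.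

Abbreviation: R50 = (2E,6E,10E,14E,18E,22E,26E,30E,35S)-3,7,11,15,19,23,27,31,35,39-decamethyltetraconta-2,6,10,14,18,22,26,30,38-nonaen-1-yl.

**Route**

Step 1
Reactants: 1 (2E,6E,10E)-geranylgeraniol
Product: 2 tert-butyl(dimethyl){[(2E,6E,10E)-3,7,11,15-tetramethylhexadeca-2,6,10,14-tetraen-1-yl]oxy}silane
Conditions: TBSCl, imidazole, DMF, 0 °C → rt
Reagents that add atoms: tert-butyldimethylsilyl chloride, CC(C)(C)[Si](C)(C)Cl
Why: Standard silylation of a primary allylic alcohol; the silyl ether masks the chain head through the organometallic steps.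

Step 2
Reactants: 2 silyl ether
Product: 3 (2E,6E,10E,14E)-16-[(tert-butyldimethylsilyl)oxy]-2,6,10,14-tetramethylhexadeca-2,6,10,14-tetraen-1-ol
Conditions: SeO2 (0.1 equiv), t-BuOOH (3 equiv), salicylic acid (0.1 equiv), CH2Cl2, 0 °C → rt, stopped at partial conversion
Reagents that add atoms: tert-butyl hydroperoxide, CC(C)(C)OO (oxygen passed on by catalytic selenium dioxide, O=[Se]=O)
Why: SeO2-catalysed allylic oxidation (ene reaction then [2,3]-sigmatropic shift) should attack the terminal isopropylidene group, the most electron-rich and least hindered olefin, and hydroxylate its E-methyl group, which fixes the E geometry of the new allylic alcohol.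

Step 3
Reactants: 3 allylic alcohol
Product: 4 {[(2E,6E,10E,14E)-16-bromo-3,7,11,15-tetramethylhexadeca-2,6,10,14-tetraen-1-yl]oxy}(tert-butyl)dimethylsilane
Conditions: CBr4, PPh3, CH2Cl2, 0 °C
Reagents that add atoms: carbon tetrabromide, BrC(Br)(Br)Br
Why: The Appel reaction converts a primary allylic alcohol to the bromide under neutral conditions without allylic transposition and leaves the silyl ether intact.

Step 4
Reactants: 4 allylic bromide (part of the material)
Product: 5 tert-butyl(dimethyl){[(2E,6E,10E,14E)-3,7,11,15-tetramethyl-16-(4-methylbenzenesulfonyl)hexadeca-2,6,10,14-tetraen-1-yl]oxy}silane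
Conditions: TolSO2Na (sodium p-toluenesulfinate), DMF, rt
Reagents that add atoms: sodium p-toluenesulfinate, [Na+].Cc1ccc(cc1)S(=O)[O-]
Why: S-alkylation of the sulfinate by SN2 at the primary allylic bromide gives the allylic sulfone with the E olefin unchanged.

Step 5
Reactants: 6 (R)-citronellyl bromide [(6R)-8-bromo-2,6-dimethyloct-2-ene]; 4 allylic bromide
Product: 8 tert-butyl{[(2E,6E,10E,14E,19S)-3,7,11,15,19,23-hexamethyltetracosa-2,6,10,14,22-pentaen-1-yl]oxy}dimethylsilane, via (R)-citronellylmagnesium bromide 7 (not isolated)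
Conditions: 6, Mg, THF, rt → 40 °C; then 4, Li2CuCl4 (3 mol %), THF, −40 → 0 °C
Reagents that add atoms: none
Why: Copper-catalysed Grignard–allylic halide cross-coupling at the primary allylic terminus should join the blocks with retention of the E olefin; the stereocentre enters here from the chiral pool, lies three bonds from the reacting carbon and cannot epimerise.

Step 6
Reactants: 8 C30 silyl ether
Product: 9 (2E,6E,10E,14E,19S)-3,7,11,15,19,23-hexamethyltetracosa-2,6,10,14,22-pentaen-1-ol
Conditions: TBAF, THF, 0 °C → rt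
Reagents that add atoms: none
Why: Fluoride cleavage of the silyl ether frees the primary allylic alcohol without touching the olefins.

Step 7
Reactants: 9 C30 alcohol
Product: 10 (2E,6E,10E,14E,19S)-1-bromo-3,7,11,15,19,23-hexamethyltetracosa-2,6,10,14,22-pentaene
Conditions: PBr3, pyridine (cat.), Et2O, −10 °C
Reagents that add atoms: phosphorus tribromide, BrP(Br)Br
Why: PBr3 bromination of a primary polyprenol at low temperature is the standard way to the E allylic bromide.

Step 8
Reactants: 5 allylic sulfone; 10 C30 bromide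
Product: 12 tert-butyl{[(2E,6E,10E,14E,18E,22E,26E,30E,35S)-3,7,11,15,19,23,27,31,35,39-decamethyl-16-(4-methylbenzenesulfonyl)tetraconta-2,6,10,14,18,22,26,30,38-nonaen-1-yl]oxy}dimethylsilane (both C16 epimers), via lithiated sulfone 11 (not isolated)
Conditions: 5, n-BuLi, THF, −78 °C; then 10, −78 → −20 °C
Reagents that add atoms: none
Why: Alkylation of the α-sulfonyl allyl anion at its sulfone-bearing carbon (sulfone-mediated head-to-tail prenyl coupling) joins the halves by SN2 at the primary allylic bromide; the new sulfone-bearing centre forms as both epimers and is removed in step 9.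

Step 9
Reactants: 12 C50 sulfone
Product: 13 tert-butyl(dimethyl)(R50-oxy)silane
Conditions: PdCl2(dppp) (5 mol %), LiBHEt3, THF, 0 °C → rt
Reagents that add atoms: none
Why: Palladium-catalysed hydride displacement of the allylic sulfinate, through a π-allyl complex of zerovalent palladium formed from PdCl2(dppp), should put hydride on the carbon that carried the sulfone and keep the position and E geometry of the adjacent olefin.

Step 10
Reactants: 13 C50 silyl ether
Product: 14 R50-OH [(2E,6E,10E,14E,18E,22E,26E,30E,35S)-3,7,11,15,19,23,27,31,35,39-decamethyltetraconta-2,6,10,14,18,22,26,30,38-nonaen-1-ol]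
Conditions: TBAF, THF, 0 °C → rt
Reagents that add atoms: none
Why: Fluoride desilylation as in step 6.

Step 11
Reactants: 14 C50 alcohol
Product: 15 R50-Br (the 1-bromide of 14)
Conditions: PBr3, pyridine (cat.), Et2O/hexane, −10 °C
Reagents that add atoms: phosphorus tribromide, BrP(Br)Br
Why: Same polyprenol bromination as in step 7.

Step 12
Reactants: 15 C50 bromide
Product: 16 (4E,8E,12E,16E,20E,24E,28E,32E,37S)-5,9,13,17,21,25,29,33,37,41-decamethyldotetraconta-4,8,12,16,20,24,28,32,40-nonaen-1-yne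
Conditions: HC≡CMgBr (3 equiv), CuCl (10 mol %), THF, 0 → 40 °C
Reagents that add atoms: ethynylmagnesium bromide, C#C[Mg]Br
Why: Copper-catalysed substitution of a primary allylic bromide by an alkynyl Grignard reagent should give the skipped enyne by attack at the unsubstituted allylic terminus with retention of the E olefin.

Step 13
Reactants: 16 terminal alkyne
Product: 19 triisopropyl{[(4E,8E,12E,16E,20E,24E,28E,32E,37S)-5,9,13,17,21,25,29,33,37,41-decamethyldotetraconta-4,8,12,16,20,24,28,32,40-nonaen-1-yn-1-yl]oxy}silane, via lithium acetylide 17 (not isolated), via lithium ynolate 18 (not isolated)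
Conditions: n-BuLi, THF, −78 °C; LiOOt-Bu (from t-BuOOH + LiN(SiMe3)2), −78 → 0 °C; i-Pr3SiOTf, −78 → 0 °C
Reagents that add atoms: tert-butyl hydroperoxide, CC(C)(C)OO (used as its lithium salt); triisopropylsilyl trifluoromethanesulfonate, CC(C)[Si](C(C)C)(C(C)C)OS(=O)(=O)C(F)(F)F
Why: Oxygen transfer from lithium tert-butyl peroxide to a lithium acetylide gives the lithium ynolate, which a bulky silyl triflate captures on oxygen to give the siloxyalkyne.

Step 14
Reactants: 20 dimethyl squarate (3,4-dimethoxycyclobut-3-ene-1,2-dione)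
Product: 21 2,3,4,4-tetramethoxycyclobut-2-en-1-one
Conditions: MeOSiMe3 (2.2 equiv), Me3SiOTf (5 mol %), CH2Cl2, −78 → 0 °C
Reagents that add atoms: methoxytrimethylsilane, CO[Si](C)(C)C
Why: Silyl triflate-catalysed ketalisation with an alkoxysilane converts one carbonyl of the dione; the remaining one, now only a vinylogous ester, should not react further.

Step 15
Reactants: 21 squarate monoketal
Product: 24 2,4,4-trimethoxy-3-methylcyclobut-2-en-1-one, via lithium alkoxide 22 (not isolated), via allylic trifluoroacetate 23 (not isolated)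
Conditions: MeLi, THF, −78 °C; (CF3CO)2O, −78 °C; then H2O, 0 °C
Reagents that add atoms: methyllithium, [Li]C; water, O
Why: 1,2-Addition of MeLi to the vinylogous ester carbonyl, then trifluoroacetylation, ionisation and hydrolysis of the methoxy-stabilised allyl cation (a 1,3-carbonyl transposition of the Stork–Danheiser type), moves the carbonyl next to the ketal and puts the methyl group on the enone β-carbon.

Step 16
Reactants: 19 siloxyalkyne; 24 cyclobutenone
Product: 27 3-hydroxy-2-methoxy-5-methyl-6-R50-cyclohexa-2,5-diene-1,4-dione, via bicyclo[2.2.0]hexenone adduct 25 (not isolated), via siloxycyclohexadienone 26 (not isolated)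
Conditions: AgNTf2 (10 mol %), CH2Cl2, −40 °C → rt; then 0.5 M HCl, THF, 0 °C
Reagents that add atoms: water, O
Why: Proposed new method: the siloxyalkyne 19, activated by monovalent silver and nucleophilic at its chain-bearing carbon, should add to the enone β-carbon of 24 (the methyl-bearing carbon, future C5), and the resulting enolate carbon (future C2) should close on the silyl-ketenium carbon (future C1), a stepwise Ficini-type [2+2] that forms C5–C6 and C1–C2 in one event and gives the cis-fused siloxycyclobutene 25. The closest known reactions are the AgNTf2-catalysed [2+2] cycloaddition of siloxyalkynes with cyclic enones and the two-carbon ring enlargement of cyclic enamines by acetylenic esters ([2+2], then cyclobutene opening), here with donor and acceptor exchanged. The four-membered ring closes by conjugate addition followed by C-attack of the enolate on the ketenium carbon; the six-membered ring is not closed but uncovered when the shared C2–C5 bond of 25 opens (four-electron electrocyclic opening, driven by the push of the siloxy group, the pull of the ketone and the strain of two fused four-membered rings) to give 26. The two ring-fusion stereocentres of 25 are transient and vanish in 26, so no stereocontrol is needed and the chain stereocentre is not touched. The step needs regioselectivity (chain carbon to C5, oxygenated carbon to C2) and site selectivity (enone C=C over C=O, alkyne over the nine chain olefins); the first is secured because the C4 ketal leaves C3=O as the only acceptor and C5 as the only β-position, the second because the siloxyalkyne is by far the most electron-rich π-bond offered to silver. Dilute acid then cleaves the silyl ether and the ketal, and the vinylogous acid settles as the 3-hydroxy-1,4-quinone 27.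

Step 17
Reactants: 27 hydroxyquinone
Product: 28 2,3-dimethoxy-5-methyl-6-R50-cyclohexa-2,5-diene-1,4-dione (the target)
Conditions: Me3SiCHN2, MeOH/toluene (1:4), 0 °C
Reagents that add atoms: (trimethylsilyl)diazomethane, C[Si](C)(C)C=[N+]=[N-]
Why: O-Methylation of a vinylogous carboxylic acid by a diazomethane surrogate under neutral conditions should give the 1,4-quinone methyl ether and avoids the base-induced cyclisation of the chain onto the quinone.

**Compound list**

1 | (2E,6E,10E)-geranylgeraniol | OC/C=C(\C)CC/C=C(\C)CC/C=C(\C)CCC=C(C)C | starting material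
2 | geranylgeranyl tert-butyldimethylsilyl ether | CC(C)(C)[Si](C)(C)OC/C=C(\C)CC/C=C(\C)CC/C=C(\C)CCC=C(C)C | intermediate
3 | (2E,6E,10E,14E)-16-[(tert-butyldimethylsilyl)oxy]-2,6,10,14-tetramethylhexadeca-2,6,10,14-tetraen-1-ol | CC(C)(C)[Si](C)(C)OC/C=C(\C)CC/C=C(\C)CC/C=C(\C)CC/C=C(\C)CO | intermediate
4 | {[(2E,6E,10E,14E)-16-bromo-3,7,11,15-tetramethylhexadeca-2,6,10,14-tetraen-1-yl]oxy}(tert-butyl)dimethylsilane | CC(C)(C)[Si](C)(C)OC/C=C(\C)CC/C=C(\C)CC/C=C(\C)CC/C=C(\C)CBr | intermediate
5 | 16-(4-methylbenzenesulfonyl) analogue of 4 | CC(C)(C)[Si](C)(C)OC/C=C(\C)CC/C=C(\C)CC/C=C(\C)CC/C=C(\C)CS(=O)(=O)c1ccc(C)cc1 | intermediate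
6 | (R)-citronellyl bromide, (6R)-8-bromo-2,6-dimethyloct-2-ene | BrCC[C@H](C)CCC=C(C)C | starting material
7 | (R)-citronellylmagnesium bromide | Br[Mg]CC[C@H](C)CCC=C(C)C | intermediate
8 | tert-butyl{[(2E,6E,10E,14E,19S)-3,7,11,15,19,23-hexamethyltetracosa-2,6,10,14,22-pentaen-1-yl]oxy}dimethylsilane | CC(C)(C)[Si](C)(C)OC/C=C(\C)CC/C=C(\C)CC/C=C(\C)CC/C=C(\C)CCC[C@H](C)CCC=C(C)C | intermediate
9 | (2E,6E,10E,14E,19S)-3,7,11,15,19,23-hexamethyltetracosa-2,6,10,14,22-pentaen-1-ol | OC/C=C(\C)CC/C=C(\C)CC/C=C(\C)CC/C=C(\C)CCC[C@H](C)CCC=C(C)C | intermediate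
10 | (2E,6E,10E,14E,19S)-1-bromo-3,7,11,15,19,23-hexamethyltetracosa-2,6,10,14,22-pentaene | BrC/C=C(\C)CC/C=C(\C)CC/C=C(\C)CC/C=C(\C)CCC[C@H](C)CCC=C(C)C | intermediate
11 | C16-lithiated sulfone 5 | CC(C)(C)[Si](C)(C)OC/C=C(\C)CC/C=C(\C)CC/C=C(\C)CC/C=C(\C)C([Li])S(=O)(=O)c1ccc(C)cc1 | intermediate
12 | C50 silyl ether carrying the 4-methylbenzenesulfonyl group at C16 (both epimers) | CC(C)(C)[Si](C)(C)OC/C=C(\C)CC/C=C(\C)CC/C=C(\C)CC/C=C(\C)C(S(=O)(=O)c1ccc(C)cc1)C/C=C(\C)CC/C=C(\C)CC/C=C(\C)CC/C=C(\C)CCC[C@H](C)CCC=C(C)C | intermediate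
13 | tert-butyl(dimethyl)(R50-oxy)silane | CC(C)(C)[Si](C)(C)OC/C=C(\C)CC/C=C(\C)CC/C=C(\C)CC/C=C(\C)CC/C=C(\C)CC/C=C(\C)CC/C=C(\C)CC/C=C(\C)CCC[C@H](C)CCC=C(C)C | intermediate
14 | R50-OH | OC/C=C(\C)CC/C=C(\C)CC/C=C(\C)CC/C=C(\C)CC/C=C(\C)CC/C=C(\C)CC/C=C(\C)CC/C=C(\C)CCC[C@H](C)CCC=C(C)C | intermediate
15 | R50-Br | BrC/C=C(\C)CC/C=C(\C)CC/C=C(\C)CC/C=C(\C)CC/C=C(\C)CC/C=C(\C)CC/C=C(\C)CC/C=C(\C)CCC[C@H](C)CCC=C(C)C | intermediate
16 | (4E,8E,12E,16E,20E,24E,28E,32E,37S)-5,9,13,17,21,25,29,33,37,41-decamethyldotetraconta-4,8,12,16,20,24,28,32,40-nonaen-1-yne | C#CC/C=C(\C)CC/C=C(\C)CC/C=C(\C)CC/C=C(\C)CC/C=C(\C)CC/C=C(\C)CC/C=C(\C)CC/C=C(\C)CCC[C@H](C)CCC=C(C)C | intermediate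
17 | lithium acetylide of 16 | [Li]C#CC/C=C(\C)CC/C=C(\C)CC/C=C(\C)CC/C=C(\C)CC/C=C(\C)CC/C=C(\C)CC/C=C(\C)CC/C=C(\C)CCC[C@H](C)CCC=C(C)C | intermediate
18 | lithium ynolate (1-lithiooxy analogue of 16) | [Li]OC#CC/C=C(\C)CC/C=C(\C)CC/C=C(\C)CC/C=C(\C)CC/C=C(\C)CC/C=C(\C)CC/C=C(\C)CC/C=C(\C)CCC[C@H](C)CCC=C(C)C | intermediate
19 | 1-(triisopropylsilyloxy) analogue of 16 (siloxyalkyne) | CC(C)[Si](C(C)C)(C(C)C)OC#CC/C=C(\C)CC/C=C(\C)CC/C=C(\C)CC/C=C(\C)CC/C=C(\C)CC/C=C(\C)CC/C=C(\C)CC/C=C(\C)CCC[C@H](C)CCC=C(C)C | intermediate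
20 | dimethyl squarate | COC1=C(OC)C(=O)C1=O | starting material
21 | 2,3,4,4-tetramethoxycyclobut-2-en-1-one | COC1=C(OC)C(OC)(OC)C1=O | intermediate
22 | lithium 2,3,4,4-tetramethoxy-1-methylcyclobut-2-en-1-olate | [Li]OC1(C)C(OC)=C(OC)C1(OC)OC | intermediate
23 | 2,3,4,4-tetramethoxy-1-methylcyclobut-2-en-1-yl trifluoroacetate | FC(F)(F)C(=O)OC1(C)C(OC)=C(OC)C1(OC)OC | intermediate
24 | 2,4,4-trimethoxy-3-methylcyclobut-2-en-1-one | COC1=C(C)C(OC)(OC)C1=O | intermediate
25 | 1,5,5-trimethoxy-4-methyl-3-R50-2-(triisopropylsilyloxy)bicyclo[2.2.0]hex-2-en-6-one (cis-fused, both diastereomers) | CC(C)[Si](C(C)C)(C(C)C)OC1=C(C/C=C(\C)CC/C=C(\C)CC/C=C(\C)CC/C=C(\C)CC/C=C(\C)CC/C=C(\C)CC/C=C(\C)CC/C=C(\C)CCC[C@H](C)CCC=C(C)C)C2(C)C(OC)(OC)C(=O)C12OC | intermediate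
26 | 2,6,6-trimethoxy-5-methyl-4-R50-3-(triisopropylsilyloxy)cyclohexa-2,4-dien-1-one | CC(C)[Si](C(C)C)(C(C)C)OC1=C(OC)C(=O)C(OC)(OC)C(C)=C1C/C=C(\C)CC/C=C(\C)CC/C=C(\C)CC/C=C(\C)CC/C=C(\C)CC/C=C(\C)CC/C=C(\C)CC/C=C(\C)CCC[C@H](C)CCC=C(C)C | intermediate
27 | 3-hydroxy-2-methoxy-5-methyl-6-R50-cyclohexa-2,5-diene-1,4-dione | OC1=C(OC)C(=O)C(C/C=C(\C)CC/C=C(\C)CC/C=C(\C)CC/C=C(\C)CC/C=C(\C)CC/C=C(\C)CC/C=C(\C)CC/C=C(\C)CCC[C@H](C)CCC=C(C)C)=C(C)C1=O | intermediate
28 | 2,3-dimethoxy-5-methyl-6-R50-cyclohexa-2,5-diene-1,4-dione (CNP0144872.1) | COC1=C(OC)C(=O)C(C/C=C(\C)CC/C=C(\C)CC/C=C(\C)CC/C=C(\C)CC/C=C(\C)CC/C=C(\C)CC/C=C(\C)CC/C=C(\C)CCC[C@H](C)CCC=C(C)C)=C(C)C1=O | target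

**Step count and risks**

Total: 17 steps. Longest linear sequence: 14 steps (1, 2, 3, 5–13, 16, 17).

Steps most likely to fail, in this order: 16, 2, 12.

Step 16. The zwitterion formed after the first C–C bond may close through oxygen (a hetero-[4+2] adduct) instead of through carbon; the silver-bound alkyne may be intercepted by the neighbouring chain olefin or add to the carbonyl group; the cyclobutenone may open to a vinylketene if the mixture has to be warmed. Fallback (sets out from 15, returns at 28), known chemistry only and no ring construction: commercial 2,3,4,5-tetramethoxytoluene (Cc1cc(OC)c(OC)c(OC)c1OC) is brominated (NBS, MeCN) to 1-bromo-2,3,4,5-tetramethoxy-6-methylbenzene F1. Bromine–lithium exchange (n-BuLi, THF, −78 °C) gives 2,3,4,5-tetramethoxy-6-methylphenyllithium F2, which with CuBr·SMe2 (10 mol %) should be allylated by 15 at the primary terminus to give 1,2,3,4-tetramethoxy-5-methyl-6-R50-benzene F3. Oxidative demethylation with (NH4)2Ce(NO3)6 (MeCN/H2O, 0 °C) then gives 28.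

Step 2. Oxidation at internal trisubstituted olefins and over-oxidation to the enal erode site selectivity at useful conversion. Fallback (sets out from 2, returns at 3), terminal functionalisation through the bromohydrin: NBS in aqueous THF (0 °C) should add to the terminal olefin to give (6E,10E,14E)-3-bromo-16-[(tert-butyldimethylsilyl)oxy]-2,6,10,14-tetramethylhexadeca-6,10,14-trien-2-ol F4. K2CO3/MeOH closes the terminal epoxide F5; H5IO6 (THF/H2O) cleaves it to (4E,8E,12E)-14-[(tert-butyldimethylsilyl)oxy]-4,8,12-trimethyltetradeca-4,8,12-trienal F6. A Wittig reaction with the stabilised ylide Ph3P=C(CH3)CO2Et gives ethyl (2E,6E,10E,14E)-16-[(tert-butyldimethylsilyl)oxy]-2,6,10,14-tetramethylhexadeca-2,6,10,14-tetraenoate F7, and i-Bu2AlH (CH2Cl2, −78 °C) reduces it to 3.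

Step 12. Attack at the substituted allylic terminus and base-induced isomerisation of the skipped enyne to an allene under the Grignard conditions. Fallback (sets out from 15, returns at 16): Stille coupling of 15 with tributyl(ethynyl)stannane (Pd2(dba)3, tri(2-furyl)phosphine, THF, 50 °C), in which the alkynyl group is delivered to the less hindered terminus of a π-allyl palladium complex under non-basic conditions; no new compound is made.

Further compounds
F1 | step 16 | 1-bromo-2,3,4,5-tetramethoxy-6-methylbenzene | Cc1c(Br)c(OC)c(OC)c(OC)c1OC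
F2 | step 16 | 2,3,4,5-tetramethoxy-6-methylphenyllithium | [Li]c1c(C)c(OC)c(OC)c(OC)c1OC
F3 | step 16 | 1,2,3,4-tetramethoxy-5-methyl-6-R50-benzene | Cc1c(C/C=C(\C)CC/C=C(\C)CC/C=C(\C)CC/C=C(\C)CC/C=C(\C)CC/C=C(\C)CC/C=C(\C)CC/C=C(\C)CCC[C@H](C)CCC=C(C)C)c(OC)c(OC)c(OC)c1OC
F4 | step 2 | (6E,10E,14E)-3-bromo-16-[(tert-butyldimethylsilyl)oxy]-2,6,10,14-tetramethylhexadeca-6,10,14-trien-2-ol | CC(C)(C)[Si](C)(C)OC/C=C(\C)CC/C=C(\C)CC/C=C(\C)CCC(Br)C(C)(C)O
F5 | step 2 | terminal 14,15-epoxide of 2 | CC(C)(C)[Si](C)(C)OC/C=C(\C)CC/C=C(\C)CC/C=C(\C)CCC1OC1(C)C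
F6 | step 2 | (4E,8E,12E)-14-[(tert-butyldimethylsilyl)oxy]-4,8,12-trimethyltetradeca-4,8,12-trienal | CC(C)(C)[Si](C)(C)OC/C=C(\C)CC/C=C(\C)CC/C=C(\C)CCC=O
F7 | step 2 | ethyl (2E,6E,10E,14E)-16-[(tert-butyldimethylsilyl)oxy]-2,6,10,14-tetramethylhexadeca-2,6,10,14-tetraenoate | CC(C)(C)[Si](C)(C)OC/C=C(\C)CC/C=C(\C)CC/C=C(\C)CC/C=C(\C)C(=O)OCC
F0 | step 12 | none | none
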